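**Retrosynthetic overview**
1. Target 30 ⇐ methyl ketone 28 (formylation, O‑methylation). The three carbinols and the ring ketone of 28 ⇐ diene 23 by a relay of hydroxyl‑directed oxidations (C7–OH → 8,8a‑epoxide → C8a–OH → OsO4 on C1=C2).
2. Key disconnection (in place of the intramolecular Diels–Alder): the C3–C4 bond of ring A, made by Ireland–Claisen ring contraction of the bicyclic δ‑lactone 19. It creates the quaternary C4 and C3 by chirality transfer.
3. 19 ⇐ dienone 17 (CBS reduction, lactonisation) ⇐ Nozaki–Hiyama–Kishi union of ring B enol triflate 11 with enal 15 (sec‑butyl centre from (S)‑2‑methylbutan‑1‑ol).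
4. 11 ⇐ (R)‑3,5‑dimethylcyclohexenone 6 (organocatalytic annulation) by α′‑alkylation, conjugate borylation and enol triflation.
5. Ring order: ring B first, then the temporary lactone ring, then ring A from that lactone; side chain last.

Assumption: decalin intermediates carry the ring numbering of the target (C1 ring ketone, C2 C(OH)Me, C3 CH‑sec‑butyl, C4 quaternary, C4a, C5 CHMe, C7 C(OH)Me, C8, C8a); β is the face of the C8a oxygen of the target, α the opposite face.
Assumption: 7, 12 and 14 are bought. The propanoate α‑carbon of 8–19 is drawn as formed by SN2 inversion; it is inconsequential because step 12 erases it.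

**Step 1**
Reactants: 1 (E)-but-2-enal; 2 tert-butyl 3-oxobutanoate
Product: 4 (5R)-5-methylcyclohex-2-en-1-one, via Michael adduct 3 (not isolated)
Conditions: (S)-2-{bis[3,5-bis(trifluoromethyl)phenyl](trimethylsilyloxy)methyl}pyrrolidine (10 mol %), PhCO2H (10 mol %), neat, 25 °C; then TsOH·H2O (20 mol %), toluene, 80 °C
Reagents that add atoms: none
Why: Iminium‑catalysed Michael addition of the β‑keto ester to the enal face not shielded by the diarylsilyloxymethyl group sets C5 (R), and acid then drives intramolecular aldol condensation, tert‑butyl ester cleavage and decarboxylation (organocatalytic Robinson‑type annulation).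

**Step 2**
Reactants: 4 (5R)-5-methylcyclohex-2-en-1-one
Product: 5 trimethyl{[(3R,5R)-3,5-dimethylcyclohex-1-en-1-yl]oxy}silane
Conditions: Me2CuLi (1.2 equiv), Me3SiCl (2 equiv), THF, −78 °C; Et3N quench
Reagents that add atoms: lithium dimethylcuprate, [Li+].C[Cu-]C; chlorotrimethylsilane, C[Si](C)(C)Cl
Why: Cuprate conjugate addition (trans to the ring methyl, a centre erased in step 3) with in situ O‑silylation gives the regiodefined enol silane.

**Step 3**
Reactants: 5 trimethyl{[(3R,5R)-3,5-dimethylcyclohex-1-en-1-yl]oxy}silane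
Product: 6 (5R)-3,5-dimethylcyclohex-2-en-1-one
Conditions: Pd(OAc)2 (10 mol %), O2 (1 atm), DMSO, 25 °C
Reagents that add atoms: none
Why: Saegusa–Ito oxidation (β‑hydride elimination from the palladium enolate) restores the enone now carrying the 3‑methyl group; the remaining stereocentre is untouched.

**Step 4**
Reactants: 6 (5R)-3,5-dimethylcyclohex-2-en-1-one; 7 ethyl (2S)-2-{[(trifluoromethyl)sulfonyl]oxy}propanoate
Product: 8 ethyl (2S)-2-[(1R,6R)-4,6-dimethyl-2-oxocyclohex-3-en-1-yl]propanoate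
Conditions: LiN(i-Pr)2 (1.05 equiv), THF, −78 °C; then 7, −78 → −20 °C
Reagents that add atoms: none
Why: Kinetic α′‑deprotonation gives the cross‑conjugated dienolate, which is C‑alkylated (SN2, inversion at the lactate carbon) anti to the neighbouring ring methyl, setting the future C4a trans to the C5 methyl.

**Step 5**
Reactants: 8 ethyl (2S)-2-[(1R,6R)-4,6-dimethyl-2-oxocyclohex-3-en-1-yl]propanoate
Product: 9 ethyl (2S)-2-[(1R,4S,6R)-4,6-dimethyl-2-oxo-4-(4,4,5,5-tetramethyl-1,3,2-dioxaborolan-2-yl)cyclohexyl]propanoate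
Conditions: CuCl (5 mol %), NaOt-Bu (10 mol %), Xantphos (5 mol %), B2pin2 (1.3 equiv), MeOH (2 equiv), THF, 25 °C
Reagents that add atoms: bis(pinacolato)diboron, CC1(C)OB(OC1(C)C)B1OC(C)(C)C(C)(C)O1
Why: Copper‑catalysed conjugate borylation: the boryl–copper species adds to the β‑carbon anti to the 5‑methyl group (trans‑3,5 rule for 5‑substituted cyclohexenones), so boron, the masked C7 hydroxyl, ends on the β face.

**Step 6**
Reactants: 9 ethyl (2S)-2-[(1R,4S,6R)-4,6-dimethyl-2-oxo-4-(4,4,5,5-tetramethyl-1,3,2-dioxaborolan-2-yl)cyclohexyl]propanoate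
Product: 11 ethyl (2S)-2-[(1R,4R,6R)-4-hydroxy-4,6-dimethyl-2-{[(trifluoromethyl)sulfonyl]oxy}cyclohex-2-en-1-yl]propanoate, via boryl enol triflate 10 (not isolated)
Conditions: KN(SiMe3)2 (1.1 equiv), THF, −78 °C; Comins' reagent (1.2 equiv), −78 → 0 °C; then 30 % H2O2, aq. NaHCO3, THF, 0 °C
Reagents that add atoms: N-(5-chloropyridin-2-yl)bis(trifluoromethanesulfonimide), O=S(=O)(N(c1ccc(Cl)cn1)S(=O)(=O)C(F)(F)F)C(F)(F)F; hydrogen peroxide, OO
Why: Kinetic enolisation at the ring methylene (not the substituted methine) and O‑triflation give the enol triflate without the retro‑aldol risk of a free β‑hydroxy ketone; buffered peroxide oxidation of the C–B bond then gives the tertiary alcohol with retention.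

**Step 7**
Reactants: 12 (2S)-2-methylbutan-1-ol
Product: 13 (2S)-2-methylbutanal
Conditions: TEMPO (1 mol %), KBr (10 mol %), NaOCl, NaHCO3, CH2Cl2/H2O, 0 °C
Reagents that add atoms: none
Why: Anelli (TEMPO/hypochlorite) oxidation gives the α‑chiral aldehyde without epimerisation; it is used at once.

**Step 8**
Reactants: 13 (2S)-2-methylbutanal; 14 2-(triphenyl-λ5-phosphanylidene)propanal
Product: 15 (2E,4S)-2,4-dimethylhex-2-enal
Conditions: CH2Cl2, 40 °C
Reagents that add atoms: none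
Why: Wittig olefination with the stabilised ylide gives the E trisubstituted enal under neutral conditions that leave the α‑stereocentre intact.

**Step 9**
Reactants: 11 ethyl (2S)-2-[(1R,4R,6R)-4-hydroxy-4,6-dimethyl-2-{[(trifluoromethyl)sulfonyl]oxy}cyclohex-2-en-1-yl]propanoate; 15 (2E,4S)-2,4-dimethylhex-2-enal
Product: 16 ethyl (2S)-2-[(1R,4R,6R)-4-hydroxy-2-[(2E,4S)-1-hydroxy-2,4-dimethylhex-2-en-1-yl]-4,6-dimethylcyclohex-2-en-1-yl]propanoate (both carbinol epimers)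
Conditions: CrCl2 (6 equiv), NiCl2 (2 mol %), DMF, 25 °C
Reagents that add atoms: none
Why: Nozaki–Hiyama–Kishi coupling (zerovalent nickel inserts into the vinyl triflate, transmetalation to chromium, 1,2‑addition to the aldehyde) tolerates the ester and the free tertiary alcohol; the new carbinol is not controlled here and is reset in steps 10 and 11.

**Step 10**
Reactants: 16 ethyl (2S)-2-[(1R,4R,6R)-4-hydroxy-2-[(2E,4S)-1-hydroxy-2,4-dimethylhex-2-en-1-yl]-4,6-dimethylcyclohex-2-en-1-yl]propanoate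
Product: 17 ethyl (2S)-2-[(1R,4R,6R)-2-[(2E,4S)-2,4-dimethylhex-2-enoyl]-4-hydroxy-4,6-dimethylcyclohex-2-en-1-yl]propanoate
Conditions: Dess–Martin periodinane (1.3 equiv), NaHCO3, CH2Cl2, 0 °C
Reagents that add atoms: none
Why: Dess–Martin oxidation converts the bis‑allylic alcohol into the cross‑conjugated dienone; the buffer protects the tertiary allylic alcohol.

**Step 11**
Reactants: 17 ethyl (2S)-2-[(1R,4R,6R)-2-[(2E,4S)-2,4-dimethylhex-2-enoyl]-4-hydroxy-4,6-dimethylcyclohex-2-en-1-yl]propanoate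
Product: 19 (1R,4S,4aR,5R,7R)-7-hydroxy-4,5,7-trimethyl-1-[(2E,4S)-4-methylhex-2-en-2-yl]-1,4,4a,5,6,7-hexahydro-3H-isochromen-3-one, via hydroxy ester 18 (not isolated)
Conditions: 2-methyl-CBS-oxazaborolidine (0.5 equiv, enantiomer giving the (1R) carbinol), catecholborane (3 equiv), toluene, −78 °C; MeOH quench; then DBU (0.3 equiv), toluene, 60 °C
Reagents that add atoms: none
Why: Corey–Bakshi–Shibata reduction: with the α‑branched cyclohexenyl arm as the large group, the chosen oxazaborolidine enantiomer gives the (1R) carbinol by 1,2‑reduction only, and base‑catalysed transesterification then closes the δ‑lactone in which H1 and H4a are cis.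

**Step 12**
Reactants: 19 (1R,4S,4aR,5R,7R)-7-hydroxy-4,5,7-trimethyl-1-[(2E,4S)-4-methylhex-2-en-2-yl]-1,4,4a,5,6,7-hexahydro-3H-isochromen-3-one
Product: 22 3α-[(2S)-butan-2-yl]-7β-hydroxy-2,4β,5α,7α-tetramethyl-3,4,4aα,5,6,7-hexahydronaphthalene-4α-carboxylic acid, via bis-silyl ketene acetal 20 (not isolated), via bis-silyl ester 21 (not isolated)
Conditions: LiN(i-Pr)2 (2.4 equiv), Me3SiCl (5 equiv), Et3N, THF, −78 → 25 °C; then toluene, 100 °C; then K2CO3, MeOH/H2O, 25 °C; acidify to pH 5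
Reagents that add atoms: chlorotrimethylsilane, C[Si](C)(C)Cl (silicon is present in 20 and 21 only)
Why: Ireland–Claisen rearrangement of a lactone silyl ketene acetal (ring contraction): the endocyclic ketene acetal must react through a boat transition state, and the new C3–C4 bond forms on the face from which the lactone oxygen departs, so the (1R) carbinol and the E alkene set the quaternary C4 (CO2H α, Me β) and C3 (sec‑butyl α) relative to H4a as in the target, while the sp2 ring‑fusion carbon keeps ring B compatible with that boat.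

**Step 13**
Reactants: 22 3α-[(2S)-butan-2-yl]-7β-hydroxy-2,4β,5α,7α-tetramethyl-3,4,4aα,5,6,7-hexahydronaphthalene-4α-carboxylic acid
Product: 23 1-{3α-[(2S)-butan-2-yl]-7β-hydroxy-2,4β,5α,7α-tetramethyl-3,4,4aα,5,6,7-hexahydronaphthalen-4α-yl}ethan-1-one
Conditions: MeLi (6 equiv), THF, 0 → 25 °C; aq. NH4Cl
Reagents that add atoms: methyllithium, [Li]C
Why: Addition of methyllithium to the lithium carboxylate gives a dilithio gem‑diolate that collapses to the methyl ketone only on work‑up, so there is no over‑addition (carboxylic acid to methyl ketone).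

**Step 14**
Reactants: 23 1-{3α-[(2S)-butan-2-yl]-7β-hydroxy-2,4β,5α,7α-tetramethyl-3,4,4aα,5,6,7-hexahydronaphthalen-4α-yl}ethan-1-one
Product: 24 1-{3α-[(2S)-butan-2-yl]-8β,8aβ-epoxy-7β-hydroxy-2,4β,5α,7α-tetramethyl-3,4,4aα,5,6,7,8,8a-octahydronaphthalen-4α-yl}ethan-1-one
Conditions: VO(acac)2 (5 mol %), t-BuOOH (1.5 equiv), CH2Cl2, 0 °C
Reagents that add atoms: tert-butyl hydroperoxide, CC(C)(C)OO
Why: Vanadium‑catalysed hydroxyl‑directed epoxidation: the pseudoaxial tertiary allylic C7–OH delivers oxygen to the β face of the C8=C8a bond only, leaving the C1=C2 alkene.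

**Step 15**
Reactants: 24 1-{3α-[(2S)-butan-2-yl]-8β,8aβ-epoxy-7β-hydroxy-2,4β,5α,7α-tetramethyl-3,4,4aα,5,6,7,8,8a-octahydronaphthalen-4α-yl}ethan-1-one
Product: 25 3α-[(2S)-butan-2-yl]-4α-(1-hydroxyethyl)-2,4β,5α,7α-tetramethyl-3,4,4aα,5,6,7,8,8a-octahydronaphthalene-7β,8aβ-diol (both side-chain carbinol epimers)
Conditions: LiBHEt3 (5 equiv), THF, 0 → 25 °C; aq. NaOH
Reagents that add atoms: none
Why: SN2 hydride opening at the less substituted C8 (trans‑diaxial, Fürst–Plattner) leaves the C8a–O bond intact, giving the β C8a carbinol cis to C7–OH and trans to H4a; the side‑chain ketone is reduced too and is re‑oxidised in step 17.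

**Step 16**
Reactants: 25 3α-[(2S)-butan-2-yl]-4α-(1-hydroxyethyl)-2,4β,5α,7α-tetramethyl-3,4,4aα,5,6,7,8,8a-octahydronaphthalene-7β,8aβ-diol
Product: 27 3α-[(2S)-butan-2-yl]-4α-(1-hydroxyethyl)-2α,4β,5α,7α-tetramethyl-4aα-decahydronaphthalene-1β,2β,7β,8aβ-tetrol, via osmate ester 26 (not isolated)
Conditions: OsO4 (1.05 equiv), TMEDA (1.1 equiv), CH2Cl2, −78 °C; then aq. Na2SO3, THF, 25 °C
Reagents that add atoms: osmium tetroxide, O=[Os](=O)(=O)=O; N,N,N′,N′-tetramethylethane-1,2-diamine, CN(C)CCN(C)C (present in 26 only)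
Why: Donohoe directed dihydroxylation: hydrogen bonding of the OsO4–TMEDA complex to the allylic C8a–OH delivers both oxygens to the β face of C1=C2, setting C2 (OH β, Me α) and C1; the remote side‑chain carbinol on the α face is too far to compete.

**Step 17**
Reactants: 27 3α-[(2S)-butan-2-yl]-4α-(1-hydroxyethyl)-2α,4β,5α,7α-tetramethyl-4aα-decahydronaphthalene-1β,2β,7β,8aβ-tetrol
Product: 28 4α-acetyl-3α-[(2S)-butan-2-yl]-2β,7β,8aβ-trihydroxy-2α,4β,5α,7α-tetramethyl-4aα-octahydronaphthalen-1(2H)-one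
Conditions: IBX (6 equiv), DMSO, 40 °C
Reagents that add atoms: none
Why: IBX oxidation converts the two secondary alcohols (C1–OH and the side‑chain carbinol) into ketones without cleaving the vicinal diols; the tertiary alcohols cannot react.

**Step 18**
Reactants: 28 4α-acetyl-3α-[(2S)-butan-2-yl]-2β,7β,8aβ-trihydroxy-2α,4β,5α,7α-tetramethyl-4aα-octahydronaphthalen-1(2H)-one
Product: 29 3-{3α-[(2S)-butan-2-yl]-2β,7β,8aβ-trihydroxy-2α,4β,5α,7α-tetramethyl-1-oxo-4aα-decahydronaphthalen-4α-yl}-3-oxopropanal (present as its enol)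
Conditions: NaH (6 equiv), HCO2Et (15 equiv), THF, 0 → 25 °C; aq. HCl to pH 4
Reagents that add atoms: ethyl formate, CCOC=O
Why: Crossed Claisen condensation: only the acetyl methyl can enolise (the ring ketone has no α‑hydrogen), and formation of the stable sodium enolate of the β‑keto aldehyde drives the reaction.

**Step 19**
Reactants: 29 3-{3α-[(2S)-butan-2-yl]-2β,7β,8aβ-trihydroxy-2α,4β,5α,7α-tetramethyl-1-oxo-4aα-decahydronaphthalen-4α-yl}-3-oxopropanal
Product: 30 (2S,3R,4S,4aR,5R,7R,8aR)-3-[(2S)-butan-2-yl]-2,7,8a-trihydroxy-4-[(2E)-3-methoxyprop-2-enoyl]-2,4,5,7-tetramethyloctahydronaphthalen-1(2H)-one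
Conditions: Me3SiCHN2 (2 equiv), MeOH/toluene 1:4, 0 °C
Reagents that add atoms: (trimethylsilyl)diazomethane, C[Si](C)(C)C=[N+]=[N-]
Why: O‑Methylation of the acidic enol by diazomethane generated in situ gives the vinylogous ester, which adopts the conjugated E geometry; the tertiary alcohols are not acidic enough to be methylated.

**Compound list**
1 | (E)-but-2-enal | C/C=C/C=O | starting material
2 | tert-butyl 3-oxobutanoate | CC(=O)CC(=O)OC(C)(C)C | starting material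
3 | tert-butyl (3R)-2-acetyl-3-methyl-5-oxopentanoate | CC(=O)C(C(=O)OC(C)(C)C)[C@H](C)CC=O | intermediate
4 | (5R)-5-methylcyclohex-2-en-1-one | O=C1C=CC[C@@H](C)C1 | intermediate
5 | trimethyl{[(3R,5R)-3,5-dimethylcyclohex-1-en-1-yl]oxy}silane | C[Si](C)(C)OC1=C[C@H](C)C[C@@H](C)C1 | intermediate
6 | (5R)-3,5-dimethylcyclohex-2-en-1-one | O=C1C=C(C)C[C@@H](C)C1 | intermediate
7 | ethyl (2S)-2-{[(trifluoromethyl)sulfonyl]oxy}propanoate | CCOC(=O)[C@H](C)OS(=O)(=O)C(F)(F)F | starting material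
8 | ethyl (2S)-2-[(1R,6R)-4,6-dimethyl-2-oxocyclohex-3-en-1-yl]propanoate | CCOC(=O)[C@@H](C)[C@H]1[C@H](C)CC(C)=CC1=O | intermediate
9 | ethyl (2S)-2-[(1R,4S,6R)-4,6-dimethyl-2-oxo-4-(4,4,5,5-tetramethyl-1,3,2-dioxaborolan-2-yl)cyclohexyl]propanoate | CCOC(=O)[C@@H](C)[C@H]1[C@H](C)C[C@@](C)(B2OC(C)(C)C(C)(C)O2)CC1=O | intermediate
10 | ethyl (2S)-2-[(1R,4S,6R)-4,6-dimethyl-4-(4,4,5,5-tetramethyl-1,3,2-dioxaborolan-2-yl)-2-{[(trifluoromethyl)sulfonyl]oxy}cyclohex-2-en-1-yl]propanoate | CCOC(=O)[C@@H](C)[C@H]1[C@H](C)C[C@@](C)(B2OC(C)(C)C(C)(C)O2)C=C1OS(=O)(=O)C(F)(F)F | intermediate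
11 | ethyl (2S)-2-[(1R,4R,6R)-4-hydroxy-4,6-dimethyl-2-{[(trifluoromethyl)sulfonyl]oxy}cyclohex-2-en-1-yl]propanoate | CCOC(=O)[C@@H](C)[C@H]1[C@H](C)C[C@@](C)(O)C=C1OS(=O)(=O)C(F)(F)F | intermediate
12 | (2S)-2-methylbutan-1-ol | CC[C@H](C)CO | starting material
13 | (2S)-2-methylbutanal | CC[C@H](C)C=O | intermediate
14 | 2-(triphenyl-λ5-phosphanylidene)propanal | CC(C=O)=P(c1ccccc1)(c1ccccc1)c1ccccc1 | starting material
15 | (2E,4S)-2,4-dimethylhex-2-enal | CC[C@H](C)/C=C(C)/C=O | intermediate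
16 | ethyl (2S)-2-[(1R,4R,6R)-4-hydroxy-2-[(2E,4S)-1-hydroxy-2,4-dimethylhex-2-en-1-yl]-4,6-dimethylcyclohex-2-en-1-yl]propanoate (both carbinol epimers) | CCOC(=O)[C@@H](C)[C@H]1[C@H](C)C[C@@](C)(O)C=C1C(O)/C(C)=C/[C@@H](C)CC | intermediate
17 | ethyl (2S)-2-[(1R,4R,6R)-2-[(2E,4S)-2,4-dimethylhex-2-enoyl]-4-hydroxy-4,6-dimethylcyclohex-2-en-1-yl]propanoate | CCOC(=O)[C@@H](C)[C@H]1[C@H](C)C[C@@](C)(O)C=C1C(=O)/C(C)=C/[C@@H](C)CC | intermediate
18 | ethyl (2S)-2-[(1R,4R,6R)-4-hydroxy-2-[(1R,2E,4S)-1-hydroxy-2,4-dimethylhex-2-en-1-yl]-4,6-dimethylcyclohex-2-en-1-yl]propanoate | CCOC(=O)[C@@H](C)[C@H]1[C@H](C)C[C@@](C)(O)C=C1[C@H](O)/C(C)=C/[C@@H](C)CC | intermediate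
19 | (1R,4S,4aR,5R,7R)-7-hydroxy-4,5,7-trimethyl-1-[(2E,4S)-4-methylhex-2-en-2-yl]-1,4,4a,5,6,7-hexahydro-3H-isochromen-3-one | C[C@@H]1C(=O)O[C@H](/C(C)=C/[C@@H](C)CC)C2=C[C@](C)(O)C[C@@H](C)[C@H]12 | intermediate
20 | O-trimethylsilyl ketene acetal of lactone 19 (C3=C4 double bond, 3-OSiMe3) with the 7-OH as its trimethylsilyl ether | CC1=C(O[Si](C)(C)C)O[C@H](/C(C)=C/[C@@H](C)CC)C2=C[C@](C)(O[Si](C)(C)C)C[C@@H](C)[C@H]12 | intermediate
21 | trimethylsilyl ester of acid 22 with the 7-OH as its trimethylsilyl ether | CC[C@H](C)[C@@H]1[C@](C)(C(=O)O[Si](C)(C)C)[C@H]2[C@H](C)C[C@@](C)(O[Si](C)(C)C)C=C2C=C1C | intermediate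
22 | 3α-[(2S)-butan-2-yl]-7β-hydroxy-2,4β,5α,7α-tetramethyl-3,4,4aα,5,6,7-hexahydronaphthalene-4α-carboxylic acid (C1=C2 and C8=C8a double bonds) | CC[C@H](C)[C@@H]1[C@](C)(C(=O)O)[C@H]2[C@H](C)C[C@@](C)(O)C=C2C=C1C | intermediate
23 | 1-{3α-[(2S)-butan-2-yl]-7β-hydroxy-2,4β,5α,7α-tetramethyl-3,4,4aα,5,6,7-hexahydronaphthalen-4α-yl}ethan-1-one | CC[C@H](C)[C@@H]1[C@](C)(C(C)=O)[C@H]2[C@H](C)C[C@@](C)(O)C=C2C=C1C | intermediate
24 | 1-{3α-[(2S)-butan-2-yl]-8β,8aβ-epoxy-7β-hydroxy-2,4β,5α,7α-tetramethyl-3,4,4aα,5,6,7,8,8a-octahydronaphthalen-4α-yl}ethan-1-one | CC[C@H](C)[C@@H]1[C@](C)(C(C)=O)[C@H]2[C@H](C)C[C@@](C)(O)[C@H]3O[C@@]23C=C1C | intermediate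
25 | 3α-[(2S)-butan-2-yl]-4α-(1-hydroxyethyl)-2,4β,5α,7α-tetramethyl-3,4,4aα,5,6,7,8,8a-octahydronaphthalene-7β,8aβ-diol (both side-chain carbinol epimers) | CC[C@H](C)[C@@H]1[C@](C)(C(C)O)[C@H]2[C@H](C)C[C@@](C)(O)C[C@]2(O)C=C1C | intermediate
26 | cyclic osmate ester of 27 across O1 and O2, TMEDA adduct | CC[C@H](C)[C@@H]1[C@](C)(C(C)O)[C@H]2[C@H](C)C[C@@](C)(O)C[C@]2(O)[C@H]3O[Os](=O)(=O)O[C@@]13C.CN(C)CCN(C)C | intermediate
27 | 3α-[(2S)-butan-2-yl]-4α-(1-hydroxyethyl)-2α,4β,5α,7α-tetramethyl-4aα-decahydronaphthalene-1β,2β,7β,8aβ-tetrol (both side-chain carbinol epimers) | CC[C@H](C)[C@@H]1[C@](C)(C(C)O)[C@H]2[C@H](C)C[C@@](C)(O)C[C@]2(O)[C@@H](O)[C@@]1(C)O | intermediate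
28 | 4α-acetyl-3α-[(2S)-butan-2-yl]-2β,7β,8aβ-trihydroxy-2α,4β,5α,7α-tetramethyl-4aα-octahydronaphthalen-1(2H)-one | CC[C@H](C)[C@@H]1[C@](C)(C(C)=O)[C@H]2[C@H](C)C[C@@](C)(O)C[C@]2(O)C(=O)[C@@]1(C)O | intermediate
29 | 3-{3α-[(2S)-butan-2-yl]-2β,7β,8aβ-trihydroxy-2α,4β,5α,7α-tetramethyl-1-oxo-4aα-decahydronaphthalen-4α-yl}-3-oxopropanal (drawn as the keto aldehyde, present as its enol) | CC[C@H](C)[C@@H]1[C@](C)(C(=O)CC=O)[C@H]2[C@H](C)C[C@@](C)(O)C[C@]2(O)C(=O)[C@@]1(C)O | intermediate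
30 | (2S,3R,4S,4aR,5R,7R,8aR)-3-[(2S)-butan-2-yl]-2,7,8a-trihydroxy-4-[(2E)-3-methoxyprop-2-enoyl]-2,4,5,7-tetramethyloctahydronaphthalen-1(2H)-one | CC[C@H](C)[C@@H]1[C@](C)(C(=O)/C=C/OC)[C@H]2[C@H](C)C[C@@](C)(O)C[C@]2(O)C(=O)[C@@]1(C)O | target

**Step count**
Total: 19 steps. Longest linear sequence: 17 steps (steps 1–6, then 9–19); the enal branch is steps 7–8.

**Steps most likely to fail, and fallbacks**

Step 4 (C‑alkylation of the dienolate by a secondary triflate; O‑alkylation or elimination may win). The fallback sets out from 6 and comes back at 8. Ketone 6 is condensed with Me2NNH2 (cat. AcOH, EtOH) to the N,N‑dimethylhydrazone F1. LiN(i-Pr)2 (THF, −78 °C) gives the softer α′ aza‑enolate, which is alkylated with 7, again anti to the ring methyl, to the hydrazone ester F2. CuCl2 in aqueous THF hydrolyses F2 to 8.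

Step 12 (the key ring contraction; the enolate of the ring‑fused, bis‑allylic lactone may fragment or fail to reach the boat geometry). The fallback sets out from 18 (step 11 worked up before the DBU treatment) and comes back at 22. ClCO2Me/pyridine converts 18 into the allylic methyl carbonate F3. LiN(SiMe3)2 and then Pd(PPh3)4 (THF, 0 → 40 °C) close ring A by intramolecular Tsuji–Trost alkylation of the ester enolate at the distal allyl terminus, giving the ring‑closed ethyl ester F4. Ionisation and attack are both anti to palladium, so the bond forms on the face the oxygen left, as in the sigmatropic step. KOSiMe3 (THF, 60 °C) cleaves the hindered ester to 22.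

Step 15 (hydride may attack the vinyl epoxide in the SN2′ sense, or the epoxide may ionise and be captured by the side‑chain oxygen). The fallback sets out from 24 and comes back at 25. LiI/AcOH (THF, −20 °C) opens the epoxide trans‑diaxially at C8 to the iodohydrin F5. Bu3SnH/AIBN (toluene, 80 °C) removes iodine by a radical chain to give the diol methyl ketone F6. NaBH4 (MeOH, 0 °C) reduces the side‑chain ketone to 25.

**Further compounds**
F1 | step 4 | (5R)-1-(2,2-dimethylhydrazinylidene)-3,5-dimethylcyclohex-2-ene | CN(C)N=C1C=C(C)C[C@@H](C)C1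
F2 | step 4 | ethyl (2S)-2-[(1R,6R)-2-(2,2-dimethylhydrazinylidene)-4,6-dimethylcyclohex-3-en-1-yl]propanoate | CCOC(=O)[C@@H](C)[C@H]1[C@H](C)CC(C)=CC1=NN(C)C
F3 | step 12 | ethyl (2S)-2-[(1R,4R,6R)-4-hydroxy-2-{(1R,2E,4S)-1-[(methoxycarbonyl)oxy]-2,4-dimethylhex-2-en-1-yl}-4,6-dimethylcyclohex-2-en-1-yl]propanoate | CCOC(=O)[C@@H](C)[C@H]1[C@H](C)C[C@@](C)(O)C=C1[C@H](OC(=O)OC)/C(C)=C/[C@@H](C)CC
F4 | step 12 | ethyl 3α-[(2S)-butan-2-yl]-7β-hydroxy-2,4β,5α,7α-tetramethyl-3,4,4aα,5,6,7-hexahydronaphthalene-4α-carboxylate | CC[C@H](C)[C@@H]1[C@](C)(C(=O)OCC)[C@H]2[C@H](C)C[C@@](C)(O)C=C2C=C1C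
F5 | step 15 | 1-{3α-[(2S)-butan-2-yl]-7β,8aβ-dihydroxy-8α-iodo-2,4β,5α,7α-tetramethyl-3,4,4aα,5,6,7,8,8a-octahydronaphthalen-4α-yl}ethan-1-one | CC[C@H](C)[C@@H]1[C@](C)(C(C)=O)[C@H]2[C@H](C)C[C@@](C)(O)[C@H](I)[C@]2(O)C=C1C
F6 | step 15 | 1-{3α-[(2S)-butan-2-yl]-7β,8aβ-dihydroxy-2,4β,5α,7α-tetramethyl-3,4,4aα,5,6,7,8,8a-octahydronaphthalen-4α-yl}ethan-1-one | CC[C@H](C)[C@@H]1[C@](C)(C(C)=O)[C@H]2[C@H](C)C[C@@](C)(O)C[C@]2(O)C=C1C
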